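The target is cut at C13=C14 (later reduced) back to a C13 methyl ketone, and the remaining C18 core is read as cyclised (5E,9E)-farnesylacetone. The key step exploits the trans-fused A/B decalin carrying the C10 methyl, the C9 side chain and the 8α oxygen, which is the anti-addition pattern of an E,E-triene, together with the C13 carbonyl oxygen, which reaches C8 through a six-membered ring. One enantioselective, proton-initiated cascade forms C4–C5, C9–C10 and C8–O, closes rings A, B and a temporary dihydropyran, and sets C5, C8, C9 and C10. Its precursor is open-chain, geometrically pure farnesylacetone; hydrolysis, olefination, asymmetric hydrogenation at C13 and acetylation finish the synthesis.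

Key step: step 2

Assumption: (2E,6E)-farnesyl bromide is bought as the geometrically defined isomer, so that farnesylacetone is obtained all-E without separating an isomer mixture; labdane atom numbers are used throughout, also for the open chain (terminal alkene C3=C4, carbonyl carbon C13).

Step 1
Reactants: 1 (2E,6E)-farnesyl bromide; 2 ethyl acetoacetate
Product: 5 (5E,9E)-farnesylacetone, via keto ester 3 (not isolated), via keto acid 4 (not isolated)
Conditions: 2 (1.3 equiv), NaH (1.25 equiv), THF, 0 °C → rt; then 2 M aq. NaOH, MeOH, 40 °C; then 1 M HCl to pH 4, 40 °C
Reagents that add atoms: none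
Why: Acetoacetic ester ketone synthesis, in which the soft sodium enolate displaces the primary allylic bromide by SN2 and saponification followed by decarboxylation of the β-keto acid leaves the methyl ketone; neither trisubstituted alkene takes part, so both stay E.

Step 2
Reactants: 5 (5E,9E)-farnesylacetone
Product: 6 sclareol oxide
Conditions: confined chiral imidodiphosphorimidate (IDPi) Brønsted acid, antipode chosen to give the 5S,10S series (5–10 mol%), perfluoro-tert-butanol, −20 → 0 °C; Et3N quench
Reagents that add atoms: none
Why: Proposed new method: the confined chiral acid protonates C3 of the terminal alkene while the chain is held in a chair–chair fold, C4 bonds to C5 and C10 to C9 in two 6-endo-trig closures (rings A and B), the C13 carbonyl oxygen adds to C8 (ring C, again 6-endo with respect to the 9E alkene) and the resulting cyclic oxocarbenium ion gives up H12 to the catalyst anion. The closest known reactions are the racemic superacid cyclisation of this very ketone to sclareol oxide and the enantioselective proton-initiated cyclisation of hydroxyl-terminated polyprenoids such as homofarnesol by chiral Brønsted acids (tin-activated binaphthols, confined IDPi acids in fluorinated alcohols); a carbonyl oxygen as terminator under a chiral acid is the untested element. C5 and C10 are set by anti addition across the 5E alkene (trans ring fusion, 10β-methyl), C9 and C8 by anti addition across the 9E alkene (equatorial C11, 8α-oxygen, axial C17), so the all-E geometry and the chair–chair fold fix the relative configuration. The absolute configuration comes from the catalyst pocket, which admits one helical sense of the fold and thus decides which face of C5 is attacked by C4; C3 and C4 themselves do not become stereocentres. The step needs protonation of the terminal alkene in preference to the inner ones and ring closure by oxygen in preference to proton loss from the C8 cation: the isopropylidene end is the most exposed alkene, a metal-free acid cannot be sequestered by chelation to the carbonyl group as a tin-based one would be, and the carbonyl oxygen closes a six-membered ring on C8.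

Step 3
Reactants: 6 sclareol oxide
Product: 7 (5S,8R,9R,10S)-8α-hydroxy-14,15-dinorlabdan-13-one
Conditions: aq. HCl (0.1 M, cat.), THF, 0 °C → rt; NaHCO3 quench
Reagents that add atoms: water, O
Why: Acid-catalysed hydration of an enol ether, in which C12 is protonated, water adds to the C13 oxocarbenium ion and the hemiketal opens to the δ-hydroxy ketone; the C8–O bond is never broken, so C8 keeps its configuration.

Step 4
Reactants: 7 (5S,8R,9R,10S)-8α-hydroxy-14,15-dinorlabdan-13-one; 8 triethyl phosphonoacetate
Product: 9 ethyl (13E)-8α-hydroxylabd-13-en-15-oate
Conditions: 8 (2.5 equiv), NaH (2.4 equiv), THF, 0 → 50 °C; SiO2 chromatography to remove the 13Z ester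
Reagents that add atoms: none
Why: Horner–Wadsworth–Emmons olefination of a methyl ketone with a stabilised phosphonate, where reversible addition and the smaller size of methyl compared with the C12 chain favour the E enoate; the phosphonate anion is too weak a base to deprotonate the tertiary C8 alcohol and no stereocentre is touched.

Step 5
Reactants: 9 ethyl (13E)-8α-hydroxylabd-13-en-15-oate
Product: 10 (13E)-labd-13-ene-8α,15-diol
Conditions: DIBAL-H (3.5 equiv), CH2Cl2, −78 → 0 °C; Rochelle salt
Reagents that add atoms: none
Why: 1,2-Reduction of an α,β-unsaturated ester to the allylic alcohol by DIBAL-H, the first equivalent being consumed by the C8 hydroxyl; alkene geometry and ring stereocentres are unaffected.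

Step 6
Reactants: 10 (13E)-labd-13-ene-8α,15-diol
Product: 11 (13S)-labdane-8α,15-diol
Conditions: Ru(OAc)2[(R)-BINAP] (1 mol%), H2 (50 atm), MeOH, 25 °C
Reagents that add atoms: none
Why: Noyori asymmetric hydrogenation of an allylic alcohol, in which the C15 hydroxyl binds ruthenium and hydrogen is delivered to one face of the E-trisubstituted alkene; the (R)-BINAP complex should set 13S, as it gives (S)-citronellol from geraniol, and the remote ring stereocentres play no part.

Step 7
Reactants: 11 (13S)-labdane-8α,15-diol
Product: 12 (13S)-8α-hydroxylabdan-15-yl acetate
Conditions: Ac2O (1.2 equiv), pyridine, CH2Cl2, 0 °C → rt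
Reagents that add atoms: acetic anhydride, CC(=O)OC(C)=O
Why: Acylation of a primary alcohol with acetic anhydride and pyridine; the tertiary, hindered C8 hydroxyl does not react under these conditions, so only O15 is acetylated.

Compound list
1 | (2E,6E)-farnesyl bromide, (2E,6E)-1-bromo-3,7,11-trimethyldodeca-2,6,10-triene | BrC/C=C(\C)CC/C=C(\C)CCC=C(C)C | starting material
2 | ethyl acetoacetate (ethyl 3-oxobutanoate) | CCOC(=O)CC(C)=O | starting material
3 | ethyl (4E,8E)-2-acetyl-5,9,13-trimethyltetradeca-4,8,12-trienoate (racemic at C2, not isolated) | CCOC(=O)C(C/C=C(\C)CC/C=C(\C)CCC=C(C)C)C(C)=O | intermediate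
4 | (4E,8E)-2-acetyl-5,9,13-trimethyltetradeca-4,8,12-trienoic acid (racemic at C2, not isolated) | OC(=O)C(C/C=C(\C)CC/C=C(\C)CCC=C(C)C)C(C)=O | intermediate
5 | (5E,9E)-farnesylacetone, (5E,9E)-6,10,14-trimethylpentadeca-5,9,13-trien-2-one | CC(=O)CC/C=C(\C)CC/C=C(\C)CCC=C(C)C | intermediate
6 | sclareol oxide, (5S,8R,9R,10S)-8α,13-epoxy-14,15-dinorlabd-12-ene | CC1=CC[C@@H]2[C@@]3(C)CCCC(C)(C)[C@@H]3CC[C@@]2(C)O1 | intermediate
7 | (5S,8R,9R,10S)-8α-hydroxy-14,15-dinorlabdan-13-one | CC(=O)CC[C@@H]1[C@@]2(C)CCCC(C)(C)[C@@H]2CC[C@@]1(C)O | intermediate
8 | triethyl phosphonoacetate | CCOC(=O)CP(=O)(OCC)OCC | starting material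
9 | ethyl (5S,8R,9R,10S,13E)-8α-hydroxylabd-13-en-15-oate | CCOC(=O)/C=C(\C)CC[C@@H]1[C@@]2(C)CCCC(C)(C)[C@@H]2CC[C@@]1(C)O | intermediate
10 | (5S,8R,9R,10S,13E)-labd-13-ene-8α,15-diol | OC/C=C(\C)CC[C@@H]1[C@@]2(C)CCCC(C)(C)[C@@H]2CC[C@@]1(C)O | intermediate
11 | (5S,8R,9R,10S,13S)-labdane-8α,15-diol | OCC[C@@H](C)CC[C@@H]1[C@@]2(C)CCCC(C)(C)[C@@H]2CC[C@@]1(C)O | intermediate
12 | (5S,8R,9R,10S,13S)-8α-hydroxylabdan-15-yl acetate (CNP0188939.1) | CC(=O)OCC[C@@H](C)CC[C@@H]1[C@@]2(C)CCCC(C)(C)[C@@H]2CC[C@@]1(C)O | target

Total step count: 7. Longest linear sequence: 7 steps (1 → 12).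

Steps most likely to fail

1. Step 2 (the step labelled as a proposed new method). Turnover may stall because the catalyst is held by hydrogen bonding to the carbonyl group or by protonation of the basic enol ether product. The pocket may also distinguish the two folds of the chain poorly, or the C8 cation may lose a proton before the oxygen closes ring C. Fallback with known chemistry, taking the absolute configuration from a resolution instead of from the catalyst: starting from 5, fluorosulfonic acid in 2-nitropropane at −78 °C, an established cyclisation of this ketone, should give racemic sclareol oxide, that is 6 together with its mirror image ent-sclareol oxide F1. Hydrolysis as in step 3 should then give 7 together with the enantiomeric ketol F2, and preparative chromatography on a chiral stationary phase separates the two, so that the route is rejoined at 7.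

2. Step 4. The olefination may show incomplete E/Z control, the two enoates may be hard to separate, and the C8 alkoxide may add in a conjugate fashion to the new enoate and close an 8,13-ether. Fallback that takes the alkene geometry from a syn-carbometalation instead of an olefination: starting from 7, kinetic deprotonation at the methyl group with LDA (the first equivalent is consumed by the C8 hydroxyl) and diethyl chlorophosphate should give the terminal enol phosphate F3, and further LDA eliminates phosphate to give the terminal alkyne F4. Zirconium-catalysed methylalumination (Me3Al, Cp2ZrCl2, CH2Cl2), which adds methyl and aluminium syn across the alkyne, followed by n-BuLi and paraformaldehyde should give the E-allylic alcohol directly, so that the route is rejoined at 10 and step 5 is not needed.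

3. Step 6. Facial selectivity may erode if the alkene migrates or isomerises on the metal before hydrogen is delivered, which low hydrogen pressure favours. The C13 epimer formed in this way would be hard to remove because C13 is far from the ring stereocentres. Fallback that uses conjugate hydride delivery to the ester instead of hydroxyl-directed hydrogenation: starting from 9, copper hydride catalysed asymmetric 1,4-reduction (Cu(OAc)2, a chiral bisphosphine such as Tol-BINAP in the antipode that gives 13S, PMHS, t-BuOH, toluene) should give the saturated ester F5, and LiAlH4 reduction of F5 rejoins the route at 11.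

Further compounds
F1 | step 2 | ent-sclareol oxide, (5R,8S,9S,10R)-8,13-epoxy-14,15-dinorlabd-12-ene | CC1=CC[C@H]2[C@]3(C)CCCC(C)(C)[C@H]3CC[C@]2(C)O1
F2 | step 2 | (5R,8S,9S,10R)-8-hydroxy-14,15-dinorlabdan-13-one | CC(=O)CC[C@H]1[C@]2(C)CCCC(C)(C)[C@H]2CC[C@]1(C)O
F3 | step 4 | diethyl (5S,8R,9R,10S)-8-hydroxy-14,15-dinorlabd-13(16)-en-13-yl phosphate | C=C(OP(=O)(OCC)OCC)CC[C@@H]1[C@@]2(C)CCCC(C)(C)[C@@H]2CC[C@@]1(C)O
F4 | step 4 | (5S,8R,9R,10S)-14,15-dinorlabd-13(16)-yn-8-ol | C#CCC[C@@H]1[C@@]2(C)CCCC(C)(C)[C@@H]2CC[C@@]1(C)O
F5 | step 6 | ethyl (5S,8R,9R,10S,13S)-8-hydroxylabdan-15-oate | CCOC(=O)C[C@@H](C)CC[C@@H]1[C@@]2(C)CCCC(C)(C)[C@@H]2CC[C@@]1(C)O
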